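The decalin is disconnected at C9–C10. The route exploits the 1,3-relationship of the C6 oxygen and C18 across C5, and the C8=C17 methylene next to C9: C18–O is tied to C6 as a five-membered cyclic ketal on a ring-A cyclohexene (C5=C10), whose ionisation gives a planar oxocarbenium ion electrophilic at C10. An allylsilane (C17–Si, C8=C9) then closes ring B through C9–C10 in one operation, creating C9 and C10, the exocyclic methylene and, after hydrolysis and reduction, C5 and C6, all relayed from the catalytically set C4 centre. The temporary ring is opened again; the butenolide carbinol pair is added last by a catalytic vinylogous aldol reaction.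

Key step: step 14

Numbering (labdane type): decalin C1–C10 (ring A = C1–C5, C10; ring B = C5–C10); C17 = exocyclic CH2 on C8; C18 = aldehyde carbon on C4; C19, C20 = methyls on C4, C10; side chain C11–C15 on C9 with a methyl on C13; butenolide O1′, C2′–C5′ with C5′ bonded to C15. α is the face opposite to the C10 methyl.

Assumption: the sense of induction in the two catalyst-controlled steps (2 and 19) is taken as drawn; should either catalyst favour the other face, its enantiomer is used.

Step 1
Reactants: 1 2,6-dimethylcyclohexan-1-one (commercial mixture of diastereomers)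
Product: 2 2,6-dimethyl-1-(trimethylsilyloxy)cyclohex-1-ene (racemic)
Conditions: Me3SiCl, sodium iodide, Et3N, MeCN, rt
Reagents that add atoms: chlorotrimethylsilane, C[Si](C)(C)Cl
Why: Silyl enol ether formation with iodotrimethylsilane made in the flask; only one (tetrasubstituted) enol ether can form, so the nucleophilic carbon of the next step is fixed.

Step 2
Reactants: 2 silyl enol ether
Product: 3 (2S)-2-(hydroxymethyl)-2,6-dimethylcyclohexan-1-one (C6 epimers)
Conditions: 37% aq. HCHO, Sc(OTf)3 (10 mol %), (R,R)-6,6'-bis(1-hydroxy-2,2-dimethylpropyl)-2,2'-bipyridine (12 mol %), DME/H2O 9:1, −20 °C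
Reagents that add atoms: formaldehyde, C=O
Why: Catalytic asymmetric hydroxymethylation of a silicon enolate (aqueous Mukaiyama aldol reaction with formaldehyde): the chiral scandium–bipyridine complex selects the enolate face and sets the quaternary centre (future C4 with C18 and C19), while the other α-centre (future C10) becomes sp2 later.

Step 3
Reactants: 3 hydroxy ketone
Product: 4 trisylhydrazone of 3
Conditions: 2,4,6-iPr3C6H2SO2NHNH2, HCl (cat.), MeCN, rt
Reagents that add atoms: 2,4,6-triisopropylbenzenesulfonohydrazide, CC(C)c1cc(C(C)C)c(S(=O)(=O)NN)c(C(C)C)c1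
Why: Hydrazone condensation gives the substrate for the Shapiro reaction as a crystalline derivative that should allow the enantiomeric purity to be raised by recrystallisation.

Step 4
Reactants: 4 hydroxy trisylhydrazone
Product: 5 tetrahydropyranyl ether of 4
Conditions: 3,4-dihydro-2H-pyran, PPTS (cat.), CH2Cl2, rt
Reagents that add atoms: 3,4-dihydro-2H-pyran, C1CC=COC1
Why: Acid-catalysed acetal (THP ether) formation; an acetal is chosen over a silyl ether because a γ-silyloxy vinyllithium could suffer 1,4 O-to-C silyl migration in step 11.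

Step 5
Reactants: 6 tert-butyl(but-3-yn-1-yloxy)dimethylsilane
Product: 8 tert-butyl{[(3Z)-4-iodo-3-[(trimethylsilyl)methyl]but-3-en-1-yl]oxy}dimethylsilane, via alkenylcopper 7 (not isolated)
Conditions: Me3SiCH2MgCl, CuBr·SMe2, Et2O/Me2S, −40 °C; 6, −25 °C; then iodine, THF, −60 → 0 °C
Reagents that add atoms: (trimethylsilyl)methylmagnesium chloride, C[Si](C)(C)C[Mg]Cl; iodine, II
Why: Carbocupration of a terminal alkyne (Normant reaction): syn addition puts Me3SiCH2 on the internal carbon (C8) and copper on the terminal one (C9), and iodinolysis with retention gives the iodide with iodine cis to CH2SiMe3, which later fixes C9.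

Step 6
Reactants: 9 (2E)-3-methylpent-2-en-4-yn-1-ol
Product: 10 4-methoxybenzyl ether of 9
Conditions: NaH, 4-MeOC6H4CH2Cl, tetrabutylammonium iodide (cat.), THF/DMF, 0 °C → rt
Reagents that add atoms: 4-methoxybenzyl chloride, COc1ccc(CCl)cc1
Why: Williamson ether synthesis protects the future C15 oxygen with a group that is stable to organolithiums and silyl triflates and is removed oxidatively.

Step 7
Reactants: 10 enyne ether
Product: 11 1-methoxy-4-({[(2E)-3-methylpenta-2,4-dien-1-yl]oxy}methyl)benzene
Conditions: H2 (1 atm), Pd/CaCO3 poisoned with Pb(OAc)2, quinoline, hexane/EtOAc, rt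
Reagents that add atoms: none
Why: Partial hydrogenation of the terminal alkyne over poisoned palladium gives the vinyl group and leaves the trisubstituted (E) alkene untouched.

Step 8
Reactants: 11 diene ether; 8 vinyl iodide
Product: 13 tert-butyl{[(3Z,7E)-9-[(4-methoxybenzyl)oxy]-7-methyl-3-[(trimethylsilyl)methyl]nona-3,7-dien-1-yl]oxy}dimethylsilane, via alkylborane 12 (not isolated)
Conditions: 9-BBN, THF, 0 °C → rt; then 8, Pd(dppf)Cl2 (5 mol %), Ph3As, Cs2CO3, DMF/H2O, rt
Reagents that add atoms: none
Why: Anti-Markovnikov hydroboration of the monosubstituted alkene of the diene with 9-BBN (the trisubstituted alkene is too hindered) followed by B-alkyl Suzuki–Miyaura coupling, which joins C9 to C11 with retention of the vinyl iodide geometry.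

Step 9
Reactants: 13 bis-ether
Product: 14 (3Z,7E)-9-[(4-methoxybenzyl)oxy]-7-methyl-3-[(trimethylsilyl)methyl]nona-3,7-dien-1-ol
Conditions: PPTS (0.2 equiv), MeOH, rt
Reagents that add atoms: none
Why: Acid-catalysed methanolysis of the primary TBS ether with an acid weak enough to spare the allylsilane and the 4-methoxybenzyl ether.

Step 10
Reactants: 14 homoallylic alcohol
Product: 15 (3Z,7E)-9-[(4-methoxybenzyl)oxy]-7-methyl-3-[(trimethylsilyl)methyl]nona-3,7-dienal
Conditions: Dess–Martin periodinane, pyridine, CH2Cl2, 0 °C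
Reagents that add atoms: none
Why: Dess–Martin oxidation under buffered, non-basic conditions gives the β,γ-unsaturated aldehyde without moving the C8=C9 double bond; it is used at once.

Step 11
Reactants: 5 trisylhydrazone THP ether; 15 aldehyde
Product: 18 allylic alcohol (C6 epimers), via vinyllithium 16 (not isolated), via vinylcerium dichloride 17 (not isolated)
Conditions: 5, n-BuLi (2.2 equiv), THF, −78 → 0 °C; CeCl3, −78 °C; then 15, −78 °C; aq. NH4Cl
Reagents that add atoms: none
Why: Shapiro reaction: the hydrazone dianion (only C10 carries an α-hydrogen) loses sulfinate and N2 to give the tetrasubstituted vinyllithium, which after transmetalation to the less basic organocerium adds to the enolisable aldehyde and forms C5–C6.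

Step 12
Reactants: 18 allylic alcohol
Product: 19 enone (C6 ketone conjugated with C5=C10)
Conditions: Dess–Martin periodinane, pyridine, CH2Cl2, 0 °C → rt
Reagents that add atoms: none
Why: Dess–Martin oxidation of the secondary allylic alcohol gives the C6 ketone and removes the C6 stereocentre.

Step 13
Reactants: 19 enone THP ether
Product: 21 cyclic methyl ketal (C6 epimers), via hydroxy enone 20 (not isolated)
Conditions: PPTS (0.2 equiv), MeOH, 3 Å molecular sieves, rt
Reagents that add atoms: methanol, CO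
Why: Acid-catalysed transacetalisation: methanolysis of the THP ether frees the C18 hydroxyl, which closes on the C6 ketone (5-exo-trig hemiketal formation, helped by the quaternary C4) and is trapped as the methyl ketal; both C6 epimers give the same cation in step 14.

Step 14
Reactants: 21 cyclic methyl ketal
Product: 23 6-oxo-18-hydroxy trans-decalin (5α-H; 9α-H; 10β-methyl; 8(17)-ene), via tricyclic enol ether 22 (not isolated)
Conditions: Me3SiOTf (0.3 equiv), CH2Cl2, −78 → −40 °C; then 0.1 M aq. oxalic acid, THF, 0 °C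
Reagents that add atoms: water, O
Why: Me3SiOTf ionises the ketal to a five-membered cyclic oxocarbenium ion whose charge is delocalised through C5=C10 onto C10 (alkoxyallyl cation); the allylsilane attacks C10 through its γ-carbon C9, loss of the silyl group from C17 leaves the C8=C17 methylene and regenerates the silyl triflate, and the resulting enol ether 22 is hydrolysed by mild acid to 23. The closest known reaction is the intramolecular Hosomi–Sakurai conjugate allylation of Lewis-acid-activated enones (an allylsilane-terminated cation–olefin cyclisation). Ring B closes by C9–C10 bond formation in the 6-endo mode with respect to both π systems (C8, C9, C5 and C10 all become ring atoms). C10 is controlled by C4: the temporary ring holds C18 in the plane of the cation, so the C4 methyl is pseudoaxial and shields its own face, C9 adds anti to it and the C10 methyl ends cis to the C4 methyl; C9 is controlled by the (Z) geometry of the allylsilane in a chair-like transition state (C11 equatorial, H9 anti to the C10 methyl); C5 is set on hydrolysis by protonation of the enol ether from the α face, anti to both axial methyls. The step needs C–C bond formation at C10 to outrun proton loss from C7 (no base is added, so that this elimination stays reversible) and needs the allylsilane to survive, which the aprotic conditions and catalytic silyl triflate should secure.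

Step 15
Reactants: 23 hydroxy ketone
Product: 24 6α,18-diol
Conditions: SmI2 (3 equiv), H2O, THF, 0 °C → rt
Reagents that add atoms: none
Why: Single-electron (ketyl) reduction: protonation of the carbinyl organosamarium should give the equatorial 6α-alcohol, the thermodynamic epimer (an axial 6β-oxygen would be syn-diaxial to the C10 and C4 methyls), as in dissolving-metal reductions of hindered cyclohexanones, whereas hydride reagents would attack from the α face.

Step 16
Reactants: 24 diol
Product: 25 6,18-bis(triethylsilyl) ether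
Conditions: Et3SiOTf (2.5 equiv), 2,6-lutidine, CH2Cl2, −78 → 0 °C
Reagents that add atoms: triethylsilyl trifluoromethanesulfonate, CC[Si](CC)(CC)OS(=O)(=O)C(F)(F)F
Why: Silylation with a silyl triflate protects both the primary and the hindered secondary hydroxyl; the primary triethylsilyl ether later serves as the latent aldehyde.

Step 17
Reactants: 25 bis-silyl ether
Product: 27 (13E)-enal (C15 aldehyde), via allylic alcohol 26 (not isolated)
Conditions: DDQ (1.2 equiv), CH2Cl2/pH 7 buffer, 0 °C; organic phase dried, then activated MnO2, CH2Cl2, rt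
Reagents that add atoms: none
Why: Oxidative cleavage of the 4-methoxybenzyl ether with DDQ followed by MnO2 oxidation of the liberated allylic alcohol; both reagents leave the silyl ethers and isolated alkenes alone and keep the (13E) geometry.

Step 18
Reactants: 28 4-methylfuran-2(5H)-one
Product: 29 4-methyl-2-(trimethylsilyloxy)furan
Conditions: Me3SiOTf, Et3N, Et2O, 0 °C
Reagents that add atoms: trimethylsilyl trifluoromethanesulfonate, C[Si](C)(C)OS(=O)(=O)C(F)(F)F
Why: Soft enolisation and O-silylation of the butenolide gives the aromatic 2-silyloxyfuran (a cyclic silyl dienolate).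

Step 19
Reactants: 27 enal; 29 silyloxyfuran
Product: 31 (15S,5′S)-hydroxy butenolide, via silyl ether 30 (not isolated)
Conditions: Ti(OiPr)4 (20 mol %), (R)-BINOL (20 mol %), Et2O, −20 °C; then citric acid, MeOH, 0 °C
Reagents that add atoms: none
Why: Catalytic enantioselective vinylogous Mukaiyama aldol reaction: the furan γ-carbon (C5′) adds to the Re face of the titanium–BINOL-bound aldehyde through an open transition state, which favours the like (threo) adduct for 2-silyloxyfurans, so C15 and C5′ are both set by the catalyst, far from the decalin stereocentres; mild methanolysis removes the O-trimethylsilyl group.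

Step 20
Reactants: 31 hydroxy butenolide
Product: 32 15-O-tert-butyldimethylsilyl ether
Conditions: t-BuMe2SiOTf, 2,6-lutidine, CH2Cl2, −78 °C
Reagents that add atoms: tert-butyldimethylsilyl trifluoromethanesulfonate, CC(C)(C)[Si](C)(C)OS(=O)(=O)C(F)(F)F
Why: Silylation of the secondary allylic alcohol under non-nucleophilic base so that it survives the next oxidation without epimerising the butenolide.

Step 21
Reactants: 32 tris-silyl ether
Product: 33 18-aldehyde
Conditions: (COCl)2, DMSO, CH2Cl2, −78 → −30 °C; then Et3N, −78 → 0 °C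
Reagents that add atoms: none
Why: Swern oxidation of a primary triethylsilyl ether: activated DMSO attacks the primary silyl ether oxygen directly and converts it into the aldehyde while the secondary silyl ethers remain; C4 has no α-hydrogen and cannot epimerise.

Step 22
Reactants: 33 aldehyde
Product: 34 target CNP0113661.1
Conditions: HF·pyridine, pyridine, THF, 0 °C → rt
Reagents that add atoms: none
Why: Fluoride-mediated cleavage of the two remaining silyl ethers under buffered, non-basic conditions that leave the butenolide (base-sensitive at C5′), the aldehyde and the exocyclic alkene intact.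

Compound list
1 | 2,6-dimethylcyclohexan-1-one (mixture of diastereomers) | CC1CCCC(C)C1=O | starting material
2 | 2,6-dimethyl-1-(trimethylsilyloxy)cyclohex-1-ene (racemic) | CC1CCCC(C)=C1O[Si](C)(C)C | intermediate
3 | (2S)-2-(hydroxymethyl)-2,6-dimethylcyclohexan-1-one (C6 epimers) | CC1CCC[C@@](C)(CO)C1=O | intermediate
4 | N'-[(2R)-2-(hydroxymethyl)-2,6-dimethylcyclohexylidene]-2,4,6-triisopropylbenzenesulfonohydrazide | CC1CCC[C@@](C)(CO)C1=NNS(=O)(=O)c1c(C(C)C)cc(C(C)C)cc1C(C)C | intermediate
5 | N'-[(2R)-2,6-dimethyl-2-[(tetrahydro-2H-pyran-2-yloxy)methyl]cyclohexylidene]-2,4,6-triisopropylbenzenesulfonohydrazide | CC1CCC[C@@](C)(COC2CCCCO2)C1=NNS(=O)(=O)c1c(C(C)C)cc(C(C)C)cc1C(C)C | intermediate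
6 | tert-butyl(but-3-yn-1-yloxy)dimethylsilane | C#CCCO[Si](C)(C)C(C)(C)C | starting material
7 | (Z)-alkenylcopper from syn addition, copper cis to CH2SiMe3 (not isolated) | [Cu]/C=C(\C[Si](C)(C)C)CCO[Si](C)(C)C(C)(C)C | intermediate
8 | tert-butyl{[(3Z)-4-iodo-3-[(trimethylsilyl)methyl]but-3-en-1-yl]oxy}dimethylsilane | I/C=C(\C[Si](C)(C)C)CCO[Si](C)(C)C(C)(C)C | intermediate
9 | (2E)-3-methylpent-2-en-4-yn-1-ol | C#C/C(C)=C/CO | starting material
10 | 1-methoxy-4-({[(2E)-3-methylpent-2-en-4-yn-1-yl]oxy}methyl)benzene | C#C/C(C)=C/COCc1ccc(OC)cc1 | intermediate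
11 | 1-methoxy-4-({[(2E)-3-methylpenta-2,4-dien-1-yl]oxy}methyl)benzene | C=C/C(C)=C/COCc1ccc(OC)cc1 | intermediate
12 | 9-[(3E)-5-[(4-methoxybenzyl)oxy]-3-methylpent-3-en-1-yl]-9-borabicyclo[3.3.1]nonane (not isolated) | COc1ccc(COC/C=C(C)/CCB2C3CCCC2CCC3)cc1 | intermediate
13 | tert-butyl{[(3Z,7E)-9-[(4-methoxybenzyl)oxy]-7-methyl-3-[(trimethylsilyl)methyl]nona-3,7-dien-1-yl]oxy}dimethylsilane | CC(C)(C)[Si](C)(C)OCC/C(C[Si](C)(C)C)=C/CC/C(C)=C/COCc1ccc(OC)cc1 | intermediate
14 | (3Z,7E)-9-[(4-methoxybenzyl)oxy]-7-methyl-3-[(trimethylsilyl)methyl]nona-3,7-dien-1-ol | OCC/C(C[Si](C)(C)C)=C/CC/C(C)=C/COCc1ccc(OC)cc1 | intermediate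
15 | (3Z,7E)-9-[(4-methoxybenzyl)oxy]-7-methyl-3-[(trimethylsilyl)methyl]nona-3,7-dienal | O=CC/C(C[Si](C)(C)C)=C/CC/C(C)=C/COCc1ccc(OC)cc1 | intermediate
16 | {(6R)-2,6-dimethyl-6-[(tetrahydro-2H-pyran-2-yloxy)methyl]cyclohex-1-en-1-yl}lithium (not isolated) | [Li]C1=C(C)CCC[C@@]1(C)COC1CCCCO1 | intermediate
17 | dichloro{(6S)-2,6-dimethyl-6-[(tetrahydro-2H-pyran-2-yloxy)methyl]cyclohex-1-en-1-yl}cerium (not isolated) | Cl[Ce](Cl)C1=C(C)CCC[C@@]1(C)COC1CCCCO1 | intermediate
18 | (3Z,7E)-1-{(6R)-2,6-dimethyl-6-[(tetrahydro-2H-pyran-2-yloxy)methyl]cyclohex-1-en-1-yl}-9-[(4-methoxybenzyl)oxy]-7-methyl-3-[(trimethylsilyl)methyl]nona-3,7-dien-1-ol (carbinol epimers) | C1CCC(OC[C@]2(C)CCCC(C)=C2C(O)C/C(C[Si](C)(C)C)=C/CC/C(C)=C/COCc2ccc(OC)cc2)OC1 | intermediate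
19 | (3Z,7E)-1-{(6R)-2,6-dimethyl-6-[(tetrahydro-2H-pyran-2-yloxy)methyl]cyclohex-1-en-1-yl}-9-[(4-methoxybenzyl)oxy]-7-methyl-3-[(trimethylsilyl)methyl]nona-3,7-dien-1-one | C1CCC(OC[C@]2(C)CCCC(C)=C2C(=O)C/C(C[Si](C)(C)C)=C/CC/C(C)=C/COCc2ccc(OC)cc2)OC1 | intermediate
20 | hydroxy enone: the C18 alcohol of 19, in equilibrium with its cyclic hemiketal (not isolated) | OC[C@]1(C)CCCC(C)=C1C(=O)C/C(C[Si](C)(C)C)=C/CC/C(C)=C/COCc1ccc(OC)cc1 | intermediate
21 | (3aR)-1-methoxy-3a,7-dimethyl-1-[(2Z,6E)-8-[(4-methoxybenzyl)oxy]-6-methyl-2-[(trimethylsilyl)methyl]octa-2,6-dien-1-yl]-1,3,3a,4,5,6-hexahydro-2-benzofuran (C1 epimers) | COC1(C/C(C[Si](C)(C)C)=C/CC/C(C)=C/COCc2ccc(OC)cc2)OC[C@]3(C)CCCC(C)=C13 | intermediate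
22 | tricyclic enol ether: decalin with C5=C6, O bridging C6 and C18, 8(17)-methylene, 4β- and 10β-methyl, 9α-H, side chain (3E)-5-[(4-methoxybenzyl)oxy]-3-methylpent-3-enyl on C9 (not isolated) | C=C1CC2=C3[C@](C)(CCC[C@@]3(C)CO2)[C@H]1CC/C(C)=C/COCc4ccc(OC)cc4 | intermediate
23 | trans-decalin hydroxy ketone: 4α-(hydroxymethyl)-4β,10β-dimethyl-8-methylidene-6-oxo, 5α-H, 9α-H, C9 side chain (3E)-5-[(4-methoxybenzyl)oxy]-3-methylpent-3-enyl | C=C1CC(=O)[C@@H]2[C@](C)(CCC[C@@]2(C)CO)[C@H]1CC/C(C)=C/COCc1ccc(OC)cc1 | intermediate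
24 | 6α,18-diol: as 23 with an equatorial 6α-hydroxyl (6β-H) | C=C1C[C@H](O)[C@@H]2[C@](C)(CCC[C@@]2(C)CO)[C@H]1CC/C(C)=C/COCc1ccc(OC)cc1 | intermediate
25 | 6α,18-bis(triethylsilyloxy) derivative of 24 | C=C1C[C@H](O[Si](CC)(CC)CC)[C@@H]2[C@](C)(CCC[C@@]2(C)CO[Si](CC)(CC)CC)[C@H]1CC/C(C)=C/COCc1ccc(OC)cc1 | intermediate
26 | (13E)-allylic alcohol: 25 without the 4-methoxybenzyl group (not isolated) | C=C1C[C@H](O[Si](CC)(CC)CC)[C@@H]2[C@](C)(CCC[C@@]2(C)CO[Si](CC)(CC)CC)[C@H]1CC/C(C)=C/CO | intermediate
27 | (13E)-enal: C15 aldehyde of 26 | C=C1C[C@H](O[Si](CC)(CC)CC)[C@@H]2[C@](C)(CCC[C@@]2(C)CO[Si](CC)(CC)CC)[C@H]1CC/C(C)=C/C=O | intermediate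
28 | 4-methylfuran-2(5H)-one | CC1=CC(=O)OC1 | starting material
29 | 4-methyl-2-(trimethylsilyloxy)furan | Cc1coc(O[Si](C)(C)C)c1 | intermediate
30 | (15S,5′S)-15-O-trimethylsilyl aldol adduct (not isolated) | C=C1C[C@H](O[Si](CC)(CC)CC)[C@@H]2[C@](C)(CCC[C@@]2(C)CO[Si](CC)(CC)CC)[C@H]1CC/C(C)=C/[C@H](O[Si](C)(C)C)[C@H]1OC(=O)C=C1C | intermediate
31 | (15S,5′S)-15-hydroxy butenolide with 6α,18-bis(triethylsilyloxy) groups | C=C1C[C@H](O[Si](CC)(CC)CC)[C@@H]2[C@](C)(CCC[C@@]2(C)CO[Si](CC)(CC)CC)[C@H]1CC/C(C)=C/[C@H](O)[C@H]1OC(=O)C=C1C | intermediate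
32 | 15-O-tert-butyldimethylsilyl ether of 31 | C=C1C[C@H](O[Si](CC)(CC)CC)[C@@H]2[C@](C)(CCC[C@@]2(C)CO[Si](CC)(CC)CC)[C@H]1CC/C(C)=C/[C@H](O[Si](C)(C)C(C)(C)C)[C@H]1OC(=O)C=C1C | intermediate
33 | 18-aldehyde with 6α-triethylsilyloxy and 15-tert-butyldimethylsilyloxy groups | C=C1C[C@H](O[Si](CC)(CC)CC)[C@@H]2[C@](C)(CCC[C@@]2(C)C=O)[C@H]1CC/C(C)=C/[C@H](O[Si](C)(C)C(C)(C)C)[C@H]1OC(=O)C=C1C | intermediate
34 | CNP0113661.1: 6α,15S-dihydroxy-8(17),13E-diene-18-al decalin with the (5′S)-4′-methylbutenolide on C15 | C=C1C[C@H](O)[C@@H]2[C@](C)(CCC[C@@]2(C)C=O)[C@H]1CC/C(C)=C/[C@H](O)[C@H]1OC(=O)C=C1C | target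

Total step count: 22. Longest linear sequence: 16 steps (from 9: steps 6, 7, 8, 9, 10, 11, 12, 13, 14, 15, 16, 17, 19, 20, 21, 22).

Steps most likely to fail

Step 14. The hindered cation may lose a proton from C7 or the allylsilane may be protodesilylated before the C9–C10 bond forms, or the chair and boat transition states may compete and erode the C9 configuration. The fallback activates the nucleophile instead of the electrophile: it sets out from enone 19, which with anhydrous tetrabutylammonium fluoride in DMF over 4 Å molecular sieves should undergo fluoride-induced intramolecular conjugate allylation (an anionic Sakurai reaction) and, after protonation of the enolate, give the THP-protected decalin ketone F1; aqueous acetic acid in THF then removes the THP group and the route is rejoined at 23.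

Step 5. Transfer of the silylmethyl group from copper to an unactivated terminal alkyne may be sluggish or poorly regioselective. The fallback builds the same trisubstituted alkene by trans-hydrometalation of an internal alkyne. It sets out from 11 and 6. Hydroboration of 11 with 9-BBN and oxidation (NaOH, H2O2) gives the primary alcohol F2, which iodine, Ph3P and imidazole convert into the iodide F3. The lithium acetylide of 6 (n-BuLi, THF/DMPU) is alkylated with F3 to the internal alkyne F4, and PPTS in MeOH frees the homopropargylic alcohol F5. Hydroxyl-directed ruthenium-catalysed trans-hydrostannation ([Cp*RuCl]4, Bu3SnH) places tin on C8 and hydrogen trans on C9 to give the stannane F6; iodine gives the (Z)-iodide F7; and coupling with Me3SiCH2MgCl under Pd(PPh3)4 catalysis (Kumada coupling, retention) returns to the route at 14.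

Step 19. The β,β-disubstituted enal may react slowly, and the titanium catalyst may give poor control of the aldehyde face or of the like/unlike ratio. The fallback sets both centres with an auxiliary and builds the butenolide afterwards. It sets out from 27. A boron-mediated oxazolidinone glycolate syn-aldol reaction with (R)-4-benzyl-3-{[(4-methoxybenzyl)oxy]acetyl}oxazolidin-2-one (Bu2BOTf, Et3N) gives the syn adduct F8. Transamination with MeNHOMe·HCl and Me3Al gives the Weinreb amide F9, t-BuMe2SiOTf gives the silyl ether F10, MeMgBr gives the methyl ketone F11, and DDQ removes the 4-methoxybenzyl group to give the α-hydroxy ketone F12. Acylation and intramolecular Wittig reaction with ketenylidenetriphenylphosphorane in toluene at 80 °C then close the 4′-methylbutenolide, and the route is rejoined at 32.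

Further compounds
F1 | step 14 | THP-protected 6-oxo trans-decalin (23 with a tetrahydropyranyl ether on O18) | C=C1CC(=O)[C@@H]2[C@](C)(CCC[C@@]2(C)COC2CCCCO2)[C@H]1CC/C(C)=C/COCc1ccc(OC)cc1
F2 | step 5 | (3E)-5-[(4-methoxybenzyl)oxy]-3-methylpent-3-en-1-ol | OCC/C(C)=C/COCc1ccc(OC)cc1
F3 | step 5 | 1-({[(2E)-5-iodo-3-methylpent-2-en-1-yl]oxy}methyl)-4-methoxybenzene | ICC/C(C)=C/COCc1ccc(OC)cc1
F4 | step 5 | tert-butyl{[(7E)-9-[(4-methoxybenzyl)oxy]-7-methylnon-7-en-3-yn-1-yl]oxy}dimethylsilane | CC(C)(C)[Si](C)(C)OCCC#CCC/C(C)=C/COCc1ccc(OC)cc1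
F5 | step 5 | (7E)-9-[(4-methoxybenzyl)oxy]-7-methylnon-7-en-3-yn-1-ol | OCCC#CCC/C(C)=C/COCc1ccc(OC)cc1
F6 | step 5 | (3Z,7E)-9-[(4-methoxybenzyl)oxy]-7-methyl-3-(tributylstannyl)nona-3,7-dien-1-ol | OCC/C([Sn](CCCC)(CCCC)CCCC)=C/CC/C(C)=C/COCc1ccc(OC)cc1
F7 | step 5 | (3Z,7E)-3-iodo-9-[(4-methoxybenzyl)oxy]-7-methylnona-3,7-dien-1-ol | OCC/C(I)=C/CC/C(C)=C/COCc1ccc(OC)cc1
F8 | step 19 | syn-glycolate aldol adduct of 27 with the (R)-4-benzyloxazolidinone auxiliary (15S-hydroxy, 4-methoxybenzyloxy on the future C5′) | C=C1C[C@H](O[Si](CC)(CC)CC)[C@@H]2[C@](C)(CCC[C@@]2(C)CO[Si](CC)(CC)CC)[C@H]1CC/C(C)=C/[C@H](O)[C@@H](OCc1ccc(OC)cc1)C(=O)N1C(=O)OC[C@H]1Cc1ccccc1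
F9 | step 19 | N-methoxy-N-methyl amide from F8 | C=C1C[C@H](O[Si](CC)(CC)CC)[C@@H]2[C@](C)(CCC[C@@]2(C)CO[Si](CC)(CC)CC)[C@H]1CC/C(C)=C/[C@H](O)[C@@H](OCc1ccc(OC)cc1)C(=O)N(C)OC
F10 | step 19 | 15-O-tert-butyldimethylsilyl ether of F9 | C=C1C[C@H](O[Si](CC)(CC)CC)[C@@H]2[C@](C)(CCC[C@@]2(C)CO[Si](CC)(CC)CC)[C@H]1CC/C(C)=C/[C@H](O[Si](C)(C)C(C)(C)C)[C@@H](OCc1ccc(OC)cc1)C(=O)N(C)OC
F11 | step 19 | methyl ketone from F10 | C=C1C[C@H](O[Si](CC)(CC)CC)[C@@H]2[C@](C)(CCC[C@@]2(C)CO[Si](CC)(CC)CC)[C@H]1CC/C(C)=C/[C@H](O[Si](C)(C)C(C)(C)C)[C@@H](OCc1ccc(OC)cc1)C(C)=O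
F12 | step 19 | α-hydroxy methyl ketone from F11 | C=C1C[C@H](O[Si](CC)(CC)CC)[C@@H]2[C@](C)(CCC[C@@]2(C)CO[Si](CC)(CC)CC)[C@H]1CC/C(C)=C/[C@H](O[Si](C)(C)C(C)(C)C)[C@@H](O)C(C)=O
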